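The constants say more once they are read as rates at the charged amounts, so we begin from the flask and what is asked of it.

starting material 34 mM; second substrate 34.0 mM; partner 34.0 mM; precatalyst 0.68 mM; impurity 0.37 mM

- the form that holds most of the catalyst when 5.0% of the starting material are converted (free catalyst / spent catalyst / catalyst intermediate B / catalyst intermediate A / precatalyst)
- its share of the catalyst then
- factor on the rate of making target when 5.0% of the starting material are converted if partner is charged twice over
- factor on the rate when 5.0% of the starting material are converted if precatalyst is charged at 6.0 mM instead

    starting material + free catalyst ⇌ catalyst intermediate A (K1 = 690 /M, k1 = 191 /M/s)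
    partner + catalyst intermediate A → free catalyst + target (k2 = 25.7 /M/s)
    second substrate + free catalyst ⇌ catalyst intermediate B (K3 = 475 /M, k3 = 224 /M/s)
    partner + catalyst intermediate B → free catalyst + second product (k4 = 29.7 /M/s)
    precatalyst ⇌ free catalyst (K5 = 1.5, k5 = 0.0474 /s)
    free catalyst + impurity → spent catalyst (k6 = 87900 /M/s)

Precatalyst releases free catalyst. Free catalyst binds starting material into catalyst intermediate A or second substrate into catalyst intermediate B, and partner turns these into target and second product, giving free catalyst back. Impurity turns free catalyst into spent catalyst, and that step has no way back.

1. The first instants. Precatalyst and free catalyst relax with a half-life of 0.146 min. Each free catalyst meets impurity at 2000 /min, faster than it meets both substrates together, 390 /min and 460 /min. So at the charged amounts 69.7% of the early free catalyst becomes spent catalyst.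

2. The middle. Catalyst intermediate A reacts with charged partner with a half-life of 0.0132 min, shorter than the release. Binding therefore shelters catalyst briefly, and it keeps returning to meet impurity.

3. The end of the loss. Each impurity takes one catalyst, and c impurity 0.37 mM is less than c precatalyst 0.68 mM, so impurity is the limiting reagent of that step. We carry one quantity, the titration share: the impurity charge divided by the catalyst charge, 54.4%. The catalyst left unspent, precatalyst counted, is 0.310 mM.

4. Our commitment. If impurity is used up by 5.0% conversion, spent catalyst holds 54.4%, more than the other forms together. It lies outside the working round, so it is no resting state. Our reckoning stops here: the two factors depend on how much precatalyst has been released at a moment for which we have no time.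

The forecast names spent catalyst at 54.4% (range 52% to 56%), a factor 1.6 for doubled partner (1.4 to 1.85), and 5.4 for more precatalyst (4.2 to 6.8). Its ground is that the impurity “scavenges free catalyst far faster than turnover occurs”.

In the flask, 5.0% conversion comes at 0.733 min. There spent catalyst holds 54.4%, doubled partner gives the factor 1.55, and 6.0 mM of precatalyst gives 5.24.

The spent catalyst stands at the titration share of 54.4%, and this flask still shows 54.4% after 30.0 min, with impurity at 0%. More than half of the catalyst is thus spent, and the 0.310 mM left unspent is shared between the working round and precatalyst, which held 13.4% of the catalyst at 0.733 min. With 6.0 mM of precatalyst, the titration share falls to 6.17% and the unspent catalyst, precatalyst counted, rises to 5.63 mM, or 18.2 times as much, while the simulated factor on the rate is smaller, at 5.24.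

(All constants are assumed; the flask was simulated.)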